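Both flavan units are the same (2R,3R)-2,3-cis C6–C3–C6 monomer, so the interflavanyl C4–C6 bond is cut last and the framework is traced to one benzylated flavylium salt. The key step closes ring C at O1–C2: acid-mediated aldol condensation of a ring-A salicylaldehyde with a ring-B α-acetoxyacetophenone, then cyclodehydration of the acyclic 2-hydroxychalcone. It exploits that C2 is bonded to the ring-A oxygen O1 and to ring B, hence a masked aryl ketone, while C3 and C4 can start planar. Biomimetic reduction (hydride, then dynamic kinetic transfer hydrogenation) gives the monomer, which is hydroxylated at C4 and used twice: as thio-activated C4 electrophile and as C6 nucleophile.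

Key step: step 3

Assumption: flavan numbering (O1, C2, C3, C4, C4a to C8a; rings A, B, C) is used, "epioritin" is (2R,3R)-2,3-cis-7,8,4'-trihydroxyflavan-3-ol and 4β means trans to the 3-oxygen; the enantiomer of the TsDPEN complex of step 5 is chosen to give the (2R,3R) alcohol.

Step 1
Reactants: 1 2,3,4-trihydroxybenzaldehyde
Product: 2 3,4-bis(benzyloxy)-2-hydroxybenzaldehyde
Conditions: BnBr (2.1 equiv), K2CO3 (2.1 equiv), DMF, 0 °C to rt
Reagents that add atoms: benzyl bromide, BrCc1ccccc1
Why: Williamson etherification in which the 2-OH, hydrogen-bonded to the formyl group, is the least nucleophilic, so two equivalents should alkylate O4 and O3 and leave free the phenol that becomes O1.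

Step 2
Reactants: 3 1-[4-(benzyloxy)phenyl]-2-bromoethan-1-one
Product: 4 2-[4-(benzyloxy)phenyl]-2-oxoethyl acetate
Conditions: KOAc, DMF, rt
Reagents that add atoms: potassium acetate, CC(=O)[O-].[K+]
Why: SN2 displacement of a primary α-keto bromide by acetate installs the oxygen that becomes the 3-hydroxyl.

Step 3
Reactants: 2 3,4-bis(benzyloxy)-2-hydroxybenzaldehyde, 4 2-[4-(benzyloxy)phenyl]-2-oxoethyl acetate
Product: 7 3-acetoxy-7,8-bis(benzyloxy)-2-[4-(benzyloxy)phenyl]chromenylium chloride, via hydroxychalcone 5 (not isolated), via hemiketal 6 (not isolated)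
Conditions: dry HCl (g), EtOAc, 0 °C then 5 °C
Reagents that add atoms: hydrogen chloride, Cl
Why: Acid-catalysed enolisation of 4 and crossed aldol condensation with the non-enolisable aldehyde 2 give α-acetoxy-2-hydroxychalcone 5, whose alkene isomers equilibrate through the protonated enone; the ring-A phenol then adds to the protonated aryl ketone carbon (future C2), forming O1–C2 and hemiketal 6, and loss of water aromatises ring C to benzopyrylium salt 7, which should precipitate and drive the sequence. The closest known reaction type is the classical acid-mediated flavylium salt synthesis from a salicylaldehyde and an ω-acyloxyacetophenone. Ring C is closed by 6-exo-trig addition of oxygen to a carbonyl carbon (hemiketalisation) followed by dehydration, a condensation–cyclodehydration that also forms the C3–C4 bond in the same flask. No stereocentre is created: C2, C3 and C4 are left planar on purpose, and their configuration is set later by steps 4 to 6 and 9. The step needs one enolisable partner, one aldehyde and one free phenol, which is secured because O7, O8 and O4' are benzylated and only the 2-OH of 2 is free; anhydrous HCl at low temperature should spare the aryl benzyl ethers and the 3-acetoxy group.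

Step 4
Reactants: 7 3-acetoxy-7,8-bis(benzyloxy)-2-[4-(benzyloxy)phenyl]chromenylium chloride
Product: 9 rac-7,8-bis(benzyloxy)-2-[4-(benzyloxy)phenyl]chroman-3-one, via enol acetate 8 (not isolated)
Conditions: Hantzsch ester (1.2 equiv), CH2Cl2, 0 °C to rt; then K2CO3 (1.5 equiv), MeOH, 0 °C, argon
Reagents that add atoms: none
Why: NADH-type hydride transfer from the dihydropyridine to C4 of the benzopyrylium cation gives 4H-chromenyl acetate 8, and mild methanolysis of this enol ester releases the enol, which tautomerises to flavan-3-one 9 with C2 formed as a racemate.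

Step 5
Reactants: 9 rac-7,8-bis(benzyloxy)-2-[4-(benzyloxy)phenyl]chroman-3-one
Product: 10 (2R,3R)-7,8-bis(benzyloxy)-2-[4-(benzyloxy)phenyl]chroman-3-ol
Conditions: RuCl(TsDPEN)(p-cymene) (cat., the enantiomer that gives the 2R,3R alcohol), HCO2H/Et3N (5:2), EtOAc, 30 °C
Reagents that add atoms: none
Why: Noyori–Ikariya asymmetric transfer hydrogenation with dynamic kinetic resolution, in which C2 (α to the ketone, benzylic and O-substituted) racemises through the enol under the amine buffer while the catalyst reduces one enantiomer faster and delivers hydride to C3 anti to the C2 aryl group, so that C2 (R) and C3 (R) are set together as the 2,3-cis pair.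

Step 6
Reactants: 10 (2R,3R)-7,8-bis(benzyloxy)-2-[4-(benzyloxy)phenyl]chroman-3-ol
Product: 11 (2R,3R,4S)-7,8-bis(benzyloxy)-2-[4-(benzyloxy)phenyl]chromane-3,4-diol
Conditions: DDQ (1.2 equiv), CH2Cl2/H2O, rt
Reagents that add atoms: water, O
Why: DDQ benzylic oxidation, in which hydride abstraction from C4 gives a cation stabilised by O7 (para) and O1 (ortho) that water should trap on the β-face, anti to the axial 3-OH, setting C4 (S, 3,4-trans); limiting the oxidant should avoid over-oxidation to the 4-ketone.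

Step 7
Reactants: 11 (2R,3R,4S)-7,8-bis(benzyloxy)-2-[4-(benzyloxy)phenyl]chromane-3,4-diol
Product: 12 (2R,3S,4S)-7,8-bis(benzyloxy)-2-[4-(benzyloxy)phenyl]-4-(benzylsulfanyl)chroman-3-ol
Conditions: BnSH (5 equiv), BF3·OEt2 (cat.), CH2Cl2, −40 °C
Reagents that add atoms: phenylmethanethiol, SCc1ccccc1
Why: Lewis-acid-promoted SN1 thiolysis of the benzylic 4-hydroxyl, in which the soft thiol in excess outcompetes ring carbon nucleophiles and should enter trans to the 3-OH (the C4 configuration of 12 is erased and reset in step 9 in any case).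

Step 8
Reactants: 11 (2R,3R,4S)-7,8-bis(benzyloxy)-2-[4-(benzyloxy)phenyl]chromane-3,4-diol
Product: 13 (2R,3S,4S)-7,8-bis(benzyloxy)-2-[4-(benzyloxy)phenyl]chromane-3,4-diyl diacetate
Conditions: Ac2O, pyridine, DMAP (cat.), CH2Cl2, rt
Reagents that add atoms: acetic anhydride, CC(=O)OC(C)=O
Why: Standard acylation of both secondary hydroxyls with retention, so that the future lower unit offers only ring carbon C6 as nucleophile and carries a C4 oxygen that a thiophilic promoter does not ionise.

Step 9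
Reactants: 12 (2R,3S,4S)-7,8-bis(benzyloxy)-2-[4-(benzyloxy)phenyl]-4-(benzylsulfanyl)chroman-3-ol, 13 (2R,3S,4S)-7,8-bis(benzyloxy)-2-[4-(benzyloxy)phenyl]chromane-3,4-diyl diacetate
Product: 14 hexa-O-benzyl-epioritin-(4β→6)-epioritin-4β-ol 3,4-di-O-acetate (acetates on the lower unit, upper 3-OH free)
Conditions: AgBF4 (2.5 equiv), THF, 0 °C, dark, argon; 13 (3 equiv)
Reagents that add atoms: none
Why: Thiophilic activation followed by Friedel–Crafts alkylation, in which Ag+ abstracts the benzylsulfanyl group of 12 and the C4 benzylic cation is captured by C6 of 13 (ortho to O7, para to O1, the most activated and least hindered ring-A position) from the β-face, trans to the axial 3-OH, setting the upper C4 (R); the 4-acetate of 13 is inert to the soft promoter and the excess of 13 should suppress self-condensation of 12.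

Step 10
Reactants: 14 hexa-O-benzyl-epioritin-(4β→6)-epioritin-4β-ol 3,4-di-O-acetate
Product: 15 hexa-O-benzyl-epioritin-(4β→6)-epioritin-4β-ol
Conditions: K2CO3 (cat.), MeOH/THF, rt
Reagents that add atoms: none
Why: Zemplén-type transesterification cleaves both acetates at the acyl carbon, so no stereocentre is touched and the benzylic C4–O bond stays intact under basic, non-ionising conditions.

Step 11
Reactants: 15 hexa-O-benzyl-epioritin-(4β→6)-epioritin-4β-ol
Product: 16 epioritin-(4β→6)-epioritin-4β-ol (CNP0391561.3)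
Conditions: H2 (1 atm), Pd(OH)2/C, THF/MeOH, rt, stopped at complete O-debenzylation
Reagents that add atoms: none
Why: Catalytic hydrogenolysis of the six aryl benzyl ethers, which under neutral conditions should be cleaved faster than the secondary benzylic C–O bonds (O1–C2 of both units, C4–OH of the lower unit), liberates the hexaphenol without touching any stereocentre.

Compound list
1 | 2,3,4-trihydroxybenzaldehyde | O=Cc1ccc(O)c(O)c1O | starting material
2 | 3,4-bis(benzyloxy)-2-hydroxybenzaldehyde | O=Cc1ccc(OCc2ccccc2)c(OCc2ccccc2)c1O | intermediate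
3 | 1-[4-(benzyloxy)phenyl]-2-bromoethan-1-one | O=C(CBr)c1ccc(OCc2ccccc2)cc1 | starting material
4 | 2-[4-(benzyloxy)phenyl]-2-oxoethyl acetate | CC(=O)OCC(=O)c1ccc(OCc2ccccc2)cc1 | intermediate
5 | (E)-1-[3,4-bis(benzyloxy)-2-hydroxyphenyl]-3-[4-(benzyloxy)phenyl]-3-oxoprop-1-en-2-yl acetate (α-acetoxy-2-hydroxychalcone, ring-A aryl cis to the aroyl group; not isolated) | CC(=O)O/C(=C/c1ccc(OCc2ccccc2)c(OCc2ccccc2)c1O)C(=O)c1ccc(OCc2ccccc2)cc1 | intermediate
6 | rac-7,8-bis(benzyloxy)-2-[4-(benzyloxy)phenyl]-2-hydroxy-2H-chromen-3-yl acetate (hemiketal; not isolated) | CC(=O)OC1=Cc2ccc(OCc3ccccc3)c(OCc3ccccc3)c2OC1(O)c1ccc(OCc2ccccc2)cc1 | intermediate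
7 | 3-acetoxy-7,8-bis(benzyloxy)-2-[4-(benzyloxy)phenyl]chromenylium chloride (flavylium salt) | CC(=O)Oc1cc2ccc(OCc3ccccc3)c(OCc3ccccc3)c2[o+]c1-c1ccc(OCc2ccccc2)cc1.[Cl-] | intermediate
8 | 7,8-bis(benzyloxy)-2-[4-(benzyloxy)phenyl]-4H-chromen-3-yl acetate (enol acetate; not isolated) | CC(=O)OC1=C(c2ccc(OCc3ccccc3)cc2)Oc2c(ccc(OCc3ccccc3)c2OCc2ccccc2)C1 | intermediate
9 | rac-7,8-bis(benzyloxy)-2-[4-(benzyloxy)phenyl]chroman-3-one | O=C1Cc2ccc(OCc3ccccc3)c(OCc3ccccc3)c2OC1c1ccc(OCc2ccccc2)cc1 | intermediate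
10 | (2R,3R)-7,8-bis(benzyloxy)-2-[4-(benzyloxy)phenyl]chroman-3-ol (2,3-cis; tri-O-benzylepioritin) | c1cc2c(c(OCc3ccccc3)c1OCc1ccccc1)O[C@H](c1ccc(OCc3ccccc3)cc1)[C@H](O)C2 | intermediate
11 | (2R,3R,4S)-7,8-bis(benzyloxy)-2-[4-(benzyloxy)phenyl]chromane-3,4-diol (2,3-cis-3,4-trans; 4β-ol) | c1cc2c(c(OCc3ccccc3)c1OCc1ccccc1)O[C@H](c1ccc(OCc3ccccc3)cc1)[C@H](O)[C@H]2O | intermediate
12 | (2R,3S,4S)-7,8-bis(benzyloxy)-2-[4-(benzyloxy)phenyl]-4-(benzylsulfanyl)chroman-3-ol (2,3-cis-3,4-trans) | c1cc2c(c(OCc3ccccc3)c1OCc1ccccc1)O[C@H](c1ccc(OCc3ccccc3)cc1)[C@H](O)[C@H]2SCc1ccccc1 | intermediate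
13 | (2R,3S,4S)-7,8-bis(benzyloxy)-2-[4-(benzyloxy)phenyl]chromane-3,4-diyl diacetate (2,3-cis-3,4-trans) | c1cc2c(c(OCc3ccccc3)c1OCc1ccccc1)O[C@H](c1ccc(OCc3ccccc3)cc1)[C@H](OC(C)=O)[C@H]2OC(C)=O | intermediate
14 | hexa-O-benzyl-epioritin-(4β→6)-epioritin-4β-ol 3,4-di-O-acetate (both units 2,3-cis-3,4-trans; acetates on the lower unit) | c1ccccc1COc1ccc([C@H]2Oc3c(ccc(OCc4ccccc4)c3OCc3ccccc3)[C@H](c3cc4c(c(OCc5ccccc5)c3OCc3ccccc3)O[C@H](c3ccc(OCc5ccccc5)cc3)[C@H](OC(C)=O)[C@H]4OC(C)=O)[C@H]2O)cc1 | intermediate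
15 | hexa-O-benzyl-epioritin-(4β→6)-epioritin-4β-ol | c1ccccc1COc1ccc([C@H]2Oc3c(ccc(OCc4ccccc4)c3OCc3ccccc3)[C@H](c3cc4c(c(OCc5ccccc5)c3OCc3ccccc3)O[C@H](c3ccc(OCc5ccccc5)cc3)[C@H](O)[C@H]4O)[C@H]2O)cc1 | intermediate
16 | epioritin-(4β→6)-epioritin-4β-ol; upper unit (2R,3R,4S), lower unit (2R,3R,4S) | Oc1ccc([C@H]2Oc3c(ccc(O)c3O)[C@H](c3cc4c(c(O)c3O)O[C@H](c3ccc(O)cc3)[C@H](O)[C@H]4O)[C@H]2O)cc1 | target

Total step count: 11. Longest linear sequence: 9 steps (1, 3, 4, 5, 6, 7, 9, 10, 11).

Steps most likely to fail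

Step 9. Capture of the C4 cation by ring A of 13 may be slower than self-alkylation of the donor through its own C6 or 3-OH and subsequent oligomerisation, because a benzylated pyrogallol-type ring is only a moderate π-nucleophile. The fallback sets out from 12 and 13 with their roles exchanged and hard instead of soft activation. Thioether 12 is acetylated (Ac2O, pyridine) to 3-O-acetyl-4β-benzylsulfanyl-tri-O-benzylepioritin F1. Diacetate 13 is then ionised at C4 with BF3·OEt2 in CH2Cl2 at −78 °C, where the thioether is untouched and the 3-acetate participates, in the presence of excess F1, whose C6 captures the cation to give the thio-capped dimer hexa-O-benzyl-3-O-acetylepioritin-(4β→6)-3-O-acetyl-4β-benzylsulfanylepioritin F2. AgBF4 in THF/H2O exchanges the terminal benzylsulfanyl group for a 4β-hydroxyl to give hexa-O-benzyl-3-O-acetylepioritin-(4β→6)-epioritin-4β-ol 3-O-acetate F3. K2CO3 in MeOH then gives 15, where the route is rejoined.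

Step 11. Hydrogenolysis of the benzylic C4–OH bond of the lower unit (activated by the para oxygen O7 once it is a free phenol) may compete with O-debenzylation, and the liberated pyrogallol-type rings may oxidise in air. The fallback sets out from 15 and masks the hydroxyls first. The three secondary hydroxyls are silylated (Et3SiOTf, 2,6-lutidine, CH2Cl2) to the tris(triethylsilyl) ether F4, in which the C4–O bond is shielded and cannot leave through a quinone methide. H2 over Pd(OH)2/C then gives the hexaphenol tris(triethylsilyl) ether F5. HF·pyridine in THF/pyridine at 0 °C releases 16.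

Step 5. Racemisation of C2 may not keep pace with reduction, eroding enantio- or cis-selectivity. The fallback sets out from 9 and replaces catalyst control by substrate control plus resolution. LiBH(s-Bu)3 in THF at −78 °C, with hydride entering anti to the 2-aryl group, gives the racemic 2,3-cis alcohol F6. Esterification with (S)-2-methoxy-2-phenylacetic acid (DCC, DMAP) gives the (2R,3R)-flavanyl (S)-2-methoxy-2-phenylacetate F7 and its (2S,3S)-flavanyl diastereomer F8, which are separated by chromatography or crystallisation. Methanolysis of F7 (K2CO3, MeOH) returns 10.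

Further compounds
F1 | step 9 | 3-O-acetyl-4β-benzylsulfanyl-tri-O-benzylepioritin | c1cc2c(c(OCc3ccccc3)c1OCc1ccccc1)O[C@H](c1ccc(OCc3ccccc3)cc1)[C@H](OC(C)=O)[C@H]2SCc1ccccc1
F2 | step 9 | hexa-O-benzyl-3-O-acetylepioritin-(4β→6)-3-O-acetyl-4β-benzylsulfanylepioritin | c1ccccc1COc1ccc([C@H]2Oc3c(ccc(OCc4ccccc4)c3OCc3ccccc3)[C@H](c3cc4c(c(OCc5ccccc5)c3OCc3ccccc3)O[C@H](c3ccc(OCc5ccccc5)cc3)[C@H](OC(C)=O)[C@H]4SCc3ccccc3)[C@H]2OC(C)=O)cc1
F3 | step 9 | hexa-O-benzyl-3-O-acetylepioritin-(4β→6)-epioritin-4β-ol 3-O-acetate | c1ccccc1COc1ccc([C@H]2Oc3c(ccc(OCc4ccccc4)c3OCc3ccccc3)[C@H](c3cc4c(c(OCc5ccccc5)c3OCc3ccccc3)O[C@H](c3ccc(OCc5ccccc5)cc3)[C@H](OC(C)=O)[C@H]4O)[C@H]2OC(C)=O)cc1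
F4 | step 11 | hexa-O-benzyl-epioritin-(4β→6)-epioritin-4β-ol tris(triethylsilyl) ether | c1ccccc1COc1ccc([C@H]2Oc3c(ccc(OCc4ccccc4)c3OCc3ccccc3)[C@H](c3cc4c(c(OCc5ccccc5)c3OCc3ccccc3)O[C@H](c3ccc(OCc5ccccc5)cc3)[C@H](O[Si](CC)(CC)CC)[C@H]4O[Si](CC)(CC)CC)[C@H]2O[Si](CC)(CC)CC)cc1
F5 | step 11 | epioritin-(4β→6)-epioritin-4β-ol tris(triethylsilyl) ether (free phenols) | Oc1ccc([C@H]2Oc3c(ccc(O)c3O)[C@H](c3cc4c(c(O)c3O)O[C@H](c3ccc(O)cc3)[C@H](O[Si](CC)(CC)CC)[C@H]4O[Si](CC)(CC)CC)[C@H]2O[Si](CC)(CC)CC)cc1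
F6 | step 5 | rac-cis-7,8-bis(benzyloxy)-2-[4-(benzyloxy)phenyl]chroman-3-ol (both enantiomers) | c1cc2c(c(OCc3ccccc3)c1OCc1ccccc1)O[C@H](c1ccc(OCc3ccccc3)cc1)[C@H](O)C2.c1cc2c(c(OCc3ccccc3)c1OCc1ccccc1)O[C@@H](c1ccc(OCc3ccccc3)cc1)[C@@H](O)C2
F7 | step 5 | (S)-2-methoxy-2-phenylacetate of the (2R,3R)-alcohol 10 | c1cc2c(c(OCc3ccccc3)c1OCc1ccccc1)O[C@H](c1ccc(OCc3ccccc3)cc1)[C@H](OC(=O)[C@@H](OC)c1ccccc1)C2
F8 | step 5 | (S)-2-methoxy-2-phenylacetate of the (2S,3S)-alcohol (discarded diastereomer) | c1cc2c(c(OCc3ccccc3)c1OCc1ccccc1)O[C@@H](c1ccc(OCc3ccccc3)cc1)[C@@H](OC(=O)[C@@H](OC)c1ccccc1)C2
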